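Slowness is the quarrel: the flask takes 75 mM of catalyst where gamma took 110 mM, the other charges unchanged, and no earlier run shows what that cut does.

| flask | left-handed substrate | right-handed substrate | partner | protic impurity | catalyst | remark | time |
|---|---|---|---|---|---|---|---|
| gamma | 1.5 M | 1.5 M | 1.2 M (fed, over 40 s) | 0.15 M | 110 mM | run made earlier; the fed solution adds 0.25 times the starting volume |  |
| flask | 1.5 M | 1.5 M | 1.20 M (fed, over 40 s) | 0.150 M | 75 mM | the fed solution adds 0.25 times the starting volume | 12 min |

gamma run (percent of the left-handed substrate and right-handed substrate together charged)

| time / min | left-handed product / % | right-handed substrate / % | right-handed product / % |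
|---|---|---|---|
| 0.333 | 11.2 | 43.3 | 7.4 |
| 0.833 | 24.0 | 34.9 | 15.0 |
| 1.50 | 24.3 | 35.1 | 15.2 |
| 2.50 | 24.1 | 35.2 | 14.8 |
| 4.00 | 24.3 | 34.9 | 15.1 |

(readings scatter by 0.3 percentage points)

- catalyst is single-handed; left-handed substrate and right-handed substrate are mirror images of each other, charged as a racemate, each of them at the stated concentration
- every charge counts on the volume at the start, and the solution that is fed holds the whole dose
- the earlier runs were read with a standard deviation of 0.3 percentage points
- no earlier run changes the charge of catalyst; that part of a forecast is a guess

* amount of left-handed product at 12 min, in percent of the left-handed substrate and right-handed substrate together charged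
* amount of right-handed substrate at 12 min, in percent of the left-handed substrate and right-handed substrate together charged
* amount of right-handed product at 12 min, in percent of the left-handed substrate and right-handed substrate together charged

Both sides start from the partner, the limiting reagent. Its charge over both substrates together gives a ceiling of 40.0% of product. Gamma stood flat from 0.833 min to 4.00 min, averaging 24.2% left-handed and 15.0% right-handed product.

The first chemist argues from slowness: with less catalyst the partner waits, the protic impurity takes its whole dose, and the flask ends at 35.0% of product. The second sees a race between coupling and quenching, and I side with the race.

Call the share of the partner charge missing from the product the leak, 2.00% in gamma, a reading with its scatter. That is less than the 12.5% which the impurity's dose makes of the partner charge, so in gamma the dose was not taken whole.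

Now replace the falling substrate and impurity curves by their means. The leak is then roughly quenching rate over coupling rate. The flask starts from gamma's substrate and impurity charges, so I take the error of those means to cancel largely between the two flasks, which is an assumption. I also take the coupling rate to go with the catalyst, a guess, and scale the leak by the catalyst ratio to 2.93%.

That gives 38.8% of product. Split as in gamma, and with the flat stretch taken on to 12 min, it is 23.9% left-handed product, 14.9% right-handed product and 35.1% right-handed substrate.

The forecast says 23.8%, 35.2% and 14.8%. It weighs “Simple competition gives a loss of about 1.2 points” against a larger loss, and its product total of 38.6% stands a little lower than mine.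

The flask gives 23.8% left-handed product, 35.2% right-handed substrate and 14.8% right-handed product, and the forecast holds.

    partner + catalyst + right-handed substrate → catalyst + right-handed product (k = 3.10 /M²/s)
    partner + catalyst + left-handed substrate → catalyst + left-handed product (k = 5.70 /M²/s)
    partner + protic impurity → quenched reagent (k = 0.180 /M/s)

The flask's leak is 3.35% against the 2.00% read in gamma, and its product stands 3.7 percentage points above the slowness view's 35.0%. That view stands closer in the neighbour with 3.0 M of partner, where the ceiling is 100%. Carrying the flask's leak gives 96.7%, the whole dose taken gives 95.0%, and the neighbour holds 95.5%, with the protic impurity down to 9.60% of its charge at 12.0 min.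

(The data are calculated from invented constants; noise was put on by code.)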